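Pestalone D is a 2-aroylbenzaldehyde. Its ketone carbon is bonded to a ring A carbon (dibromo-orcinol ring) that lies next to the free phenol C–OH. On ring B (prenylresorcinol ring) it is bonded to a carbon that lies next to the formyl-bearing carbon. This O–C(aryl)–C(aryl)–C(=O)–C–C–CHO array is folded back into a 3-aryloxyphthalide. The ring A oxygen is tied to the future formyl carbon, the future ketone is the lactone carbonyl, and a third bromine marks the ring A carbon to be acylated. Selective Br/Li exchange then triggers acyl capture across the phthalide and a double fragmentation. This forges the tetra-ortho-substituted aryl–carbonyl bond and releases ketone, aldehyde and phenol at once.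

Key step: step 8

Assumption: the target SMILES holds no stereocentre and no fixed axis, so it is treated as achiral and no asymmetric step is needed. The lactol/acetal carbon of 6 and 9–12 is racemic and is erased in step 8.

Step 1
Reactants: 1 methyl 3,5-dihydroxybenzoate
Product: 2 methyl 2-formyl-3,5-dihydroxybenzoate
Conditions: POCl3, DMF, MeCN, 0 °C to rt; then ice-water
Reagents that add atoms: N,N-dimethylformamide, CN(C)C=O; water, O
Why: Vilsmeier–Haack formylation should strike the position ortho to one hydroxyl and para to the other, as it does with orcinol, rather than the site between the two hydroxyls.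

Step 2
Reactants: 2 methyl 2-formyl-3,5-dihydroxybenzoate
Product: 3 methyl 2-bromo-6-formyl-3,5-dihydroxybenzoate
Conditions: NBS (1.0 equiv), MeCN, −10 to 0 °C
Reagents that add atoms: N-bromosuccinimide, O=C1CCC(=O)N1Br
Why: Electrophilic aromatic bromination should go para to the aldehyde-chelated hydroxyl and ortho to the other one, the usual halogenation site of 2,4-dihydroxybenzaldehydes, and leave the CH between the two oxygens free.

Step 3
Reactants: 3 methyl 2-bromo-6-formyl-3,5-dihydroxybenzoate
Product: 4 methyl 2-bromo-6-formyl-3,5-bis(methoxymethoxy)benzoate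
Conditions: MOMCl (3 equiv), i-Pr2NEt, CH2Cl2, 0 °C to reflux
Reagents that add atoms: chloromethyl methyl ether, COCCl
Why: Williamson-type O-alkylation caps both phenols, excess reagent and warming also taking the chelated one, and MOM withstands Pd(0), hydroxide and organolithium yet leaves under mild acid.

Step 4
Reactants: 4 methyl 2-bromo-6-formyl-3,5-bis(methoxymethoxy)benzoate
Product: 5 methyl 2-formyl-3,5-bis(methoxymethoxy)-6-(3-methylbut-2-en-1-yl)benzoate
Conditions: tributyl(prenyl)stannane, Pd(PPh3)4 (cat.), DMF, 90 °C
Reagents that add atoms: tributyl(3-methylbut-2-en-1-yl)stannane, CCCC[Sn](CCCC)(CCCC)CC=C(C)C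
Why: Stille cross-coupling tolerates aldehyde, ester and acetals, and prenylstannanes normally transfer their unbranched terminus, so the 3-methylbut-2-enyl group should replace bromine.

Step 5
Reactants: 5 methyl 2-formyl-3,5-bis(methoxymethoxy)-6-(3-methylbut-2-en-1-yl)benzoate
Product: 6 3-hydroxy-4,6-bis(methoxymethoxy)-7-(3-methylbut-2-en-1-yl)isobenzofuran-1(3H)-one (racemic lactol, ring tautomer of the 2-formylbenzoic acid)
Conditions: LiOH, THF/H2O, rt; then 1 M HCl to pH 4, 0 °C
Reagents that add atoms: lithium hydroxide, [Li+].[OH-]
Why: Saponification of the hindered ester should be accelerated by neighbouring-group participation of the ortho-formyl group (its hydrate anion attacks the ester), and the acid then rests as the 3-hydroxyphthalide by ring–chain tautomerism.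

Step 6
Reactants: 7 3-methoxy-5-methylphenol (orcinol monomethyl ether)
Product: 8 2,4,6-tribromo-3-methoxy-5-methylphenol
Conditions: Br2 (3.1 equiv), AcOH, rt
Reagents that add atoms: bromine, BrBr
Why: Exhaustive electrophilic aromatic bromination fills all three free positions, each ortho or para to OH and OMe, so no selectivity is needed.

Step 7
Reactants: 6 3-hydroxy-4,6-bis(methoxymethoxy)-7-(3-methylbut-2-en-1-yl)isobenzofuran-1(3H)-one; 8 2,4,6-tribromo-3-methoxy-5-methylphenol
Product: 10 3-(2,4,6-tribromo-3-methoxy-5-methylphenoxy)-4,6-bis(methoxymethoxy)-7-(3-methylbut-2-en-1-yl)isobenzofuran-1(3H)-one (racemic), via 3-chlorophthalide 9 (not isolated)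
Conditions: 1-chloro-N,N,2-trimethylpropenylamine (1.05 equiv), CH2Cl2, 0 °C; then 8, i-Pr2NEt, 0 °C to rt
Reagents that add atoms: 1-chloro-N,N,2-trimethylprop-1-en-1-amine, CC(C)=C(Cl)N(C)C (its chlorine is held only by intermediate 9)
Why: Neutral chlorodehydroxylation by the α-chloroenamine gives the pseudo-acid chloride, and the known O-alkylation of phenols by 3-halophthalides should follow at C3, which is oxocarbenium-like through its ortho and para alkoxy groups, rather than at the prenyl-shielded carbonyl, while 8 has no free ring carbon for C-alkylation.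

Step 8
Reactants: 10 3-(2,4,6-tribromo-3-methoxy-5-methylphenoxy)-4,6-bis(methoxymethoxy)-7-(3-methylbut-2-en-1-yl)isobenzofuran-1(3H)-one
Product: 14 2-(3,5-dibromo-2-hydroxy-6-methoxy-4-methylbenzoyl)-4,6-bis(methoxymethoxy)-3-(3-methylbut-2-en-1-yl)benzaldehyde, via aryllithium 11 (not isolated), via bridged lithium alkoxide 12 (not isolated), via lithium phenolate 13 (not isolated)
Conditions: n-BuLi (1.0 equiv), THF/Et2O, high dilution, −100 to −78 °C; then AcOH, −78 °C
Reagents that add atoms: n-butyllithium, [Li]CCCC (its lithium is held only by intermediates 11–13)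
Why: Proposed new method: n-BuLi should exchange the ring A bromine lying between the two oxygen substituents to give aryllithium 11, whose carbanion adds across the phthalide to the lactone carbonyl (7-exo-trig, giving the dibenzo-fused 2,8-dioxabicyclo[3.2.1]octane alkoxide 12), and 12 should collapse by cleaving first the C1–O2 lactone bond and then the C3–OAr acetal bond, so that ketone, aldehyde and phenolate 13 appear together and the temporary ring is opened again. The closest known reaction types are the Parham cyclisation (halogen–lithium exchange followed by intramolecular acylation by an ester or lactone) and the halogen–metal-exchange-induced anionic Fries rearrangement of o-bromoaryl esters; new here is the 3-aryloxyphthalide pseudo-ester, whose acyl group is reached through a seven-membered instead of a four-membered transition state and whose tether carbon is released as the aldehyde. No ring and no stereocentre remain in the product, since the only stereocentre of racemic 10 (C3) becomes the planar formyl carbon. Site selectivity among three C–Br bonds is needed and should be secured by the flanking OMe and acetal oxygens, which make this aryllithium the inductively and chelation-stabilised, thermodynamically preferred one, with fast ArLi/ArBr exchange funnelling other lithio isomers to it, and no remaining bromine is ortho to lithium, so aryne formation is closed. Chemoselectivity rests on exchange at −100 °C outrunning addition of n-BuLi to the hindered, donor-deactivated lactone and deprotonation of C3–H, and over-addition is excluded because the aldehyde is unveiled only when the carbanion has been consumed. The tether turns the slow bimolecular assembly of a tetra-ortho-substituted benzophenone into an intramolecular event, and the cold AcOH quench should forestall a Cannizzaro–Tishchenko-type hydride shift from the hemiacetal alkoxide to the ketone.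

Step 9
Reactants: 14 2-(3,5-dibromo-2-hydroxy-6-methoxy-4-methylbenzoyl)-4,6-bis(methoxymethoxy)-3-(3-methylbut-2-en-1-yl)benzaldehyde
Product: 15 pestalone D, 2-(3,5-dibromo-2-hydroxy-6-methoxy-4-methylbenzoyl)-4,6-dihydroxy-3-(3-methylbut-2-en-1-yl)benzaldehyde
Conditions: 2 M aq. HCl (cat. amount relative to solvent water), THF/i-PrOH, 40 °C, exclusion of light
Reagents that add atoms: none
Why: Acid-catalysed acetal hydrolysis removes both MOM groups, and dilute acid at mild temperature should spare the prenyl alkene (no chroman closure), the aryl methyl ether and the C–Br bonds while avoiding base, to which 2-aroylbenzaldehydes are sensitive.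

Compound list
1 | methyl 3,5-dihydroxybenzoate | COC(=O)c1cc(O)cc(O)c1 | starting material
2 | methyl 2-formyl-3,5-dihydroxybenzoate | COC(=O)c1cc(O)cc(O)c1C=O | intermediate
3 | methyl 2-bromo-6-formyl-3,5-dihydroxybenzoate | COC(=O)c1c(Br)c(O)cc(O)c1C=O | intermediate
4 | methyl 2-bromo-6-formyl-3,5-bis(methoxymethoxy)benzoate | COC(=O)c1c(Br)c(OCOC)cc(OCOC)c1C=O | intermediate
5 | methyl 2-formyl-3,5-bis(methoxymethoxy)-6-(3-methylbut-2-en-1-yl)benzoate | COC(=O)c1c(CC=C(C)C)c(OCOC)cc(OCOC)c1C=O | intermediate
6 | 3-hydroxy-4,6-bis(methoxymethoxy)-7-(3-methylbut-2-en-1-yl)isobenzofuran-1(3H)-one (racemic) | O=C1OC(O)c2c1c(CC=C(C)C)c(OCOC)cc2OCOC | intermediate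
7 | 3-methoxy-5-methylphenol | COc1cc(C)cc(O)c1 | starting material
8 | 2,4,6-tribromo-3-methoxy-5-methylphenol | COc1c(Br)c(C)c(Br)c(O)c1Br | intermediate
9 | 3-chloro-4,6-bis(methoxymethoxy)-7-(3-methylbut-2-en-1-yl)isobenzofuran-1(3H)-one (racemic, not isolated) | O=C1OC(Cl)c2c1c(CC=C(C)C)c(OCOC)cc2OCOC | intermediate
10 | 3-(2,4,6-tribromo-3-methoxy-5-methylphenoxy)-4,6-bis(methoxymethoxy)-7-(3-methylbut-2-en-1-yl)isobenzofuran-1(3H)-one (racemic) | O=C1OC(Oc3c(Br)c(OC)c(Br)c(C)c3Br)c2c1c(CC=C(C)C)c(OCOC)cc2OCOC | intermediate
11 | 2-lithio-4,6-dibromo-3-methoxy-5-methylphenoxy phthalide (aryllithium from 10, racemic, not isolated) | O=C1OC(Oc3c([Li])c(OC)c(Br)c(C)c3Br)c2c1c(CC=C(C)C)c(OCOC)cc2OCOC | intermediate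
12 | dibenzo-fused 2,8-dioxabicyclo[3.2.1]octane lithium alkoxide (tetrahedral adduct, racemic, not isolated) | [Li]OC12OC(Oc3c(Br)c(C)c(Br)c(OC)c31)c1c(OCOC)cc(OCOC)c(CC=C(C)C)c12 | intermediate
13 | lithium phenolate of 14 (not isolated) | COc1c(Br)c(C)c(Br)c(O[Li])c1C(=O)c1c(C=O)c(OCOC)cc(OCOC)c1CC=C(C)C | intermediate
14 | 2-(3,5-dibromo-2-hydroxy-6-methoxy-4-methylbenzoyl)-4,6-bis(methoxymethoxy)-3-(3-methylbut-2-en-1-yl)benzaldehyde | COc1c(Br)c(C)c(Br)c(O)c1C(=O)c1c(C=O)c(OCOC)cc(OCOC)c1CC=C(C)C | intermediate
15 | pestalone D | COc1c(Br)c(C)c(Br)c(O)c1C(=O)c1c(C=O)c(O)cc(O)c1CC=C(C)C | target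

Total step count: 9. Longest linear sequence: 8 (steps 1–5, 7, 8, 9).

Steps most likely to fail

1. Step 8 (Proposed new method). Lithium–bromine exchange may occur at a bromine next to the methyl group. The aryl anion may be quenched by proton transfer from C3–H. A hydride shift may follow ring opening before the quench.
The fallback uses known intermolecular chemistry and sets out from 8 and 5. Phenol 8 would be capped with MOMCl/i-Pr2NEt to give 1,3,5-tribromo-2-methoxy-4-(methoxymethoxy)-6-methylbenzene F1. Here the site of exchange can be tested by a proton quench on this simple arene before any ring B material is committed. Aldehyde ester 5 would be reduced with NaBH4 in MeOH, with spontaneous lactonisation, to 4,6-bis(methoxymethoxy)-7-(3-methylbut-2-en-1-yl)phthalide F2. n-BuLi at −78 °C would convert F1 into the aryllithium F3. F3 adds to F2 (aryllithium addition to a phthalide, the lactol alkoxide blocking a second addition) to give the 2-(hydroxymethyl)benzophenone F4. Dess–Martin oxidation would give the tris-MOM keto aldehyde F5. The acid conditions of step 9 would remove all three MOM groups, so the fallback comes back to the route at 15.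

2. Step 7. The hindered phenoxide may attack the carbonyl instead of C3 and open the ring to the normal aryl ester. Substitution may be too slow, or the chloride or the product may ionise and hydrolyse on handling.
The fallback sets out from 6 and changes from base-mediated substitution to the trichloroacetimidate method. Cl3CCN and catalytic DBU in CH2Cl2 would give the 3-(trichloroacetimidoyloxy)phthalide F6. F6 would be treated with the acidic phenol 8 over 4 Å molecular sieves at −40 °C, self-promoted or with catalytic TMSOTf. The aryloxy group is then delivered only to the oxocarbenium carbon, and the fallback comes back at 10.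

3. Step 4. Transmetalation of the bulky prenylstannane at the di-ortho-substituted arylpalladium may be slow. Allylic transposition may attach the branched 1,1-dimethylallyl terminus.
The fallback sets out from 4 and builds the prenyl group in two stages. Stille coupling with allyltributylstannane, where both termini give the same product, would give methyl 2-allyl-6-formyl-3,5-bis(methoxymethoxy)benzoate F7. Olefin cross-metathesis with excess 2-methylbut-2-ene (Grubbs II catalyst, CH2Cl2, 40 °C) would install the trisubstituted alkene and come back at 5.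

Further compounds
F1 | step 8 | 1,3,5-tribromo-2-methoxy-4-(methoxymethoxy)-6-methylbenzene | COCOc1c(Br)c(OC)c(Br)c(C)c1Br
F2 | step 8 | 4,6-bis(methoxymethoxy)-7-(3-methylbut-2-en-1-yl)isobenzofuran-1(3H)-one | O=C1OCc2c1c(CC=C(C)C)c(OCOC)cc2OCOC
F3 | step 8 | [3,5-dibromo-2-methoxy-6-(methoxymethoxy)-4-methylphenyl]lithium | [Li]c1c(OC)c(Br)c(C)c(Br)c1OCOC
F4 | step 8 | [3,5-dibromo-2-methoxy-6-(methoxymethoxy)-4-methylphenyl][2-(hydroxymethyl)-3,5-bis(methoxymethoxy)-6-(3-methylbut-2-en-1-yl)phenyl]methanone | COCOc1c(Br)c(C)c(Br)c(OC)c1C(=O)c1c(CO)c(OCOC)cc(OCOC)c1CC=C(C)C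
F5 | step 8 | 2-[3,5-dibromo-2-methoxy-6-(methoxymethoxy)-4-methylbenzoyl]-4,6-bis(methoxymethoxy)-3-(3-methylbut-2-en-1-yl)benzaldehyde | COCOc1c(Br)c(C)c(Br)c(OC)c1C(=O)c1c(C=O)c(OCOC)cc(OCOC)c1CC=C(C)C
F6 | step 7 | 4,6-bis(methoxymethoxy)-7-(3-methylbut-2-en-1-yl)-3-oxo-1,3-dihydroisobenzofuran-1-yl 2,2,2-trichloroacetimidate (racemic) | N=C(OC1OC(=O)c2c1c(OCOC)cc(OCOC)c2CC=C(C)C)C(Cl)(Cl)Cl
F7 | step 4 | methyl 2-allyl-6-formyl-3,5-bis(methoxymethoxy)benzoate | COC(=O)c1c(CC=C)c(OCOC)cc(OCOC)c1C=O
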